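**Strategy.** The plan rests on the bond between C3 of the 4H-chromen-4-one ring and C1' of the pendant aryl ring. C3 is α to the C4 carbonyl; with C2 excised it is simply the methyl carbon of a C2v-symmetric 3,5-diprenylphloroacetophenone. Because this enolate carbon and C1' (para to O-4', ortho to O-2') are both innately nucleophilic, C1' is polarity-reversed as an aryl bromide. A palladium-catalysed ketone α-arylation unites the tris-MOM acetophenone and the prenylated bromoanisole, giving the complete deoxybenzoin skeleton with all three prenyl groups in place; DMF-DMA then inserts C2, and acid unmasks the phenols and closes the pyranone.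

Key step: step 5

Remark on stereochemistry: the target has no stereocentre and no stereogenic double bond (each prenyl alkene carries two identical methyl groups), so it is achiral and no stereocontrol is needed. The only stereo-element on the way, the enamine geometry of 9, is lost on ring closure.

Step 1
Reactants: 1 1-(2,4,6-trihydroxyphenyl)ethanone (phloroacetophenone)
Product: 2 1-[2,4,6-trihydroxy-3,5-bis(3-methylbut-2-en-1-yl)phenyl]ethanone
Conditions: prenyl bromide (2.2 equiv), 10% aq KOH, 0 °C → rt
Reagents that add atoms: prenyl bromide (1-bromo-3-methylbut-2-ene), CC(C)=CCBr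
Why: Nuclear C-prenylation of the ambident phloroglucinol phenolate, where water shields the oxygens and steers the soft allylic bromide to carbon; the two free ring positions are equivalent, so double alkylation should give the single 3,5-isomer, to be separated from mono- and over-alkylated material by chromatography.

Step 2
Reactants: 2 1-[2,4,6-trihydroxy-3,5-bis(3-methylbut-2-en-1-yl)phenyl]ethanone
Product: 3 1-[2,4,6-tris(methoxymethoxy)-3,5-bis(3-methylbut-2-en-1-yl)phenyl]ethanone
Conditions: NaH (3.3 equiv), MOMCl (3.6 equiv), DMF, 0 °C → rt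
Reagents that add atoms: chloromethyl methyl ether (MOMCl), COCCl
Why: Williamson-type O-alkylation of the sodium phenolates with the hard electrophile MOMCl, with NaH breaking the hydrogen bond of the chelated ortho-hydroxyls so that all three phenols are masked against the base of step 5.

Step 3
Reactants: 4 4-bromo-3-methoxyphenol
Product: 5 1-bromo-2-methoxy-4-(methoxymethoxy)benzene
Conditions: NaH, MOMCl, THF, 0 °C → rt
Reagents that add atoms: chloromethyl methyl ether (MOMCl), COCCl
Why: Williamson-type MOM ether formation, which protects the phenol and installs the stronger ortho-directing group for step 4.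

Step 4
Reactants: 5 1-bromo-2-methoxy-4-(methoxymethoxy)benzene
Product: 7 1-bromo-2-methoxy-4-(methoxymethoxy)-3-(3-methylbut-2-en-1-yl)benzene, via aryllithium 6 (not isolated)
Conditions: LiTMP (1.2 equiv), THF, −78 °C; then CuBr·SMe2 (10 mol %), prenyl bromide, −78 → 0 °C
Reagents that add atoms: prenyl bromide (1-bromo-3-methylbut-2-ene), CC(C)=CCBr
Why: Directed ortho-metalation at the hydrogen flanked by OMOM and OMe, the most acidic and doubly chelation-activated site, using a hindered amide base that does not undergo bromine–lithium exchange (the bromine is meta to the lithiated carbon, so no aryne can form), followed by copper-catalysed SN2 allylation that should deliver the linear prenyl group.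

Step 5
Reactants: 3 1-[2,4,6-tris(methoxymethoxy)-3,5-bis(3-methylbut-2-en-1-yl)phenyl]ethanone (1.2 equiv) and 7 1-bromo-2-methoxy-4-(methoxymethoxy)-3-(3-methylbut-2-en-1-yl)benzene
Product: 8 2-[2-methoxy-4-(methoxymethoxy)-3-(3-methylbut-2-en-1-yl)phenyl]-1-[2,4,6-tris(methoxymethoxy)-3,5-bis(3-methylbut-2-en-1-yl)phenyl]ethanone
Conditions: Pd2(dba)3 (2.5 mol %), XPhos (6 mol %), NaOtBu (2.2 equiv), toluene, 80 °C
Reagents that add atoms: none
Why: Buchwald–Hartwig–Miura-type ketone α-arylation: Pd(0)/XPhos inserts into the C–Br bond of 7, the sodium enolate of 3 displaces bromide on Pd(II), and reductive elimination from the C-bound arylpalladium enolate forms the bond between the ketone α-carbon (the future C3) and C1' of the aryl ring. The step unites two carbons that are both innately nucleophilic, the enolate carbon and an arene carbon para to O-4' and ortho to O-2', by reversing the polarity of the latter through oxidative addition. No ring is closed and no stereocentre is formed. The step needs monoarylation rather than diarylation and C–C coupling rather than aldol or Heck pathways: the bulky biarylphosphine, the ortho-methoxy group of 7 and the hindered, more acidic product enolate (held by the second equivalent of base) should stop the reaction at the monoaryl stage, the carbonyl of 3 is shielded by two ortho OMOM groups against self-condensation, and the trisubstituted prenyl alkenes are poor Heck acceptors that sit meta to the C–Pd bond and cannot cyclise onto it. MOM acetals and prenyl groups should be inert to NaOtBu at 80 °C.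

Step 6
Reactants: 8 2-[2-methoxy-4-(methoxymethoxy)-3-(3-methylbut-2-en-1-yl)phenyl]-1-[2,4,6-tris(methoxymethoxy)-3,5-bis(3-methylbut-2-en-1-yl)phenyl]ethanone
Product: 10 5,7-dihydroxy-3-[4-hydroxy-2-methoxy-3-(3-methylbut-2-en-1-yl)phenyl]-6,8-bis(3-methylbut-2-en-1-yl)-4H-chromen-4-one, via enaminone 9 (not isolated)
Conditions: Me2NCH(OMe)2 (3 equiv), toluene, 100 °C; evaporate; then 3 M aq HCl–MeOH, 45 °C
Reagents that add atoms: N,N-dimethylformamide dimethyl acetal (DMF-DMA), COC(OC)N(C)C
Why: Condensation of the doubly activated methylene of 8 with DMF-DMA gives the aminomethylene ketone 9 (all phenols are masked, so none can be O-methylated), and acid methanolysis of the four MOM acetals then frees the two equivalent ortho-hydroxyls, one of which adds to the β-carbon of the protonated enaminone and expels dimethylamine (6-endo-trig addition–elimination, the classical deoxybenzoin-to-isoflavone C1 insertion), with mild acid and moderate temperature chosen so that the ortho-prenyl phenols are not cyclised to chromans.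

**Compound list**

1 | 1-(2,4,6-trihydroxyphenyl)ethanone | CC(=O)c1c(O)cc(O)cc1O | starting material
2 | 1-[2,4,6-trihydroxy-3,5-bis(3-methylbut-2-en-1-yl)phenyl]ethanone | CC(=O)c1c(O)c(CC=C(C)C)c(O)c(CC=C(C)C)c1O | intermediate
3 | 1-[2,4,6-tris(methoxymethoxy)-3,5-bis(3-methylbut-2-en-1-yl)phenyl]ethanone | CC(=O)c1c(OCOC)c(CC=C(C)C)c(OCOC)c(CC=C(C)C)c1OCOC | intermediate
4 | 4-bromo-3-methoxyphenol | COc1cc(O)ccc1Br | starting material
5 | 1-bromo-2-methoxy-4-(methoxymethoxy)benzene | COCOc1ccc(Br)c(OC)c1 | intermediate
6 | [3-bromo-2-methoxy-6-(methoxymethoxy)phenyl]lithium (aryllithium, not isolated) | COCOc1ccc(Br)c(OC)c1[Li] | intermediate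
7 | 1-bromo-2-methoxy-4-(methoxymethoxy)-3-(3-methylbut-2-en-1-yl)benzene | COCOc1ccc(Br)c(OC)c1CC=C(C)C | intermediate
8 | 2-[2-methoxy-4-(methoxymethoxy)-3-(3-methylbut-2-en-1-yl)phenyl]-1-[2,4,6-tris(methoxymethoxy)-3,5-bis(3-methylbut-2-en-1-yl)phenyl]ethanone | COCOc1ccc(CC(=O)c2c(OCOC)c(CC=C(C)C)c(OCOC)c(CC=C(C)C)c2OCOC)c(OC)c1CC=C(C)C | intermediate
9 | (E)-3-(dimethylamino)-2-[2-methoxy-4-(methoxymethoxy)-3-(3-methylbut-2-en-1-yl)phenyl]-1-[2,4,6-tris(methoxymethoxy)-3,5-bis(3-methylbut-2-en-1-yl)phenyl]prop-2-en-1-one (enaminone, not isolated) | CN(C)/C=C(\c1ccc(OCOC)c(CC=C(C)C)c1OC)C(=O)c1c(OCOC)c(CC=C(C)C)c(OCOC)c(CC=C(C)C)c1OCOC | intermediate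
10 | 5,7-dihydroxy-3-[4-hydroxy-2-methoxy-3-(3-methylbut-2-en-1-yl)phenyl]-6,8-bis(3-methylbut-2-en-1-yl)-4H-chromen-4-one | COc1c(-c2coc3c(CC=C(C)C)c(O)c(CC=C(C)C)c(O)c3c2=O)ccc(O)c1CC=C(C)C | target

**Total step count:** 6
**Longest linear sequence:** 4 steps (steps 1, 2, 5, 6; the other branch, steps 3, 4, 5, 6, is equally long)

**Steps most likely to fail, with fallbacks**

1. Step 5 (key α-arylation). Oxidative addition into the electron-rich, ortho-substituted C–Br bond may be slow, so that hydrodehalogenation of 7 or stalling of the hindered enolate coupling competes. The fallback forms the same bond by a Suzuki–Miyaura coupling; it sets out from 2 and 7 and comes back to the route at 10.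
   - Compound 2 is protected with MOMCl and iPr2NEt in CH2Cl2, which should leave one chelated hydroxyl free, to give 1-[2-hydroxy-4,6-bis(methoxymethoxy)-3,5-bis(3-methylbut-2-en-1-yl)phenyl]ethanone F1.
   - DMF-DMA in toluene at 90 °C should convert it into (E)-3-(dimethylamino)-1-[2-hydroxy-4,6-bis(methoxymethoxy)-3,5-bis(3-methylbut-2-en-1-yl)phenyl]prop-2-en-1-one F2.
   - Iodine (1.05 equiv) with pyridine in CHCl3 at 0 °C should iodinate the enaminone carbon and close the ring to 3-iodo-5,7-bis(methoxymethoxy)-6,8-bis(3-methylbut-2-en-1-yl)-4H-chromen-4-one F3.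
   - In parallel, bromine–lithium exchange of 7 (n-BuLi, THF, −78 °C) and quenching with iPrOBpin should give 2-[2-methoxy-4-(methoxymethoxy)-3-(3-methylbut-2-en-1-yl)phenyl]-4,4,5,5-tetramethyl-1,3,2-dioxaborolane F4.
   - Coupling of the two (Pd(dppf)Cl2, K2CO3, dioxane–water, 80 °C) should give 3-[2-methoxy-4-(methoxymethoxy)-3-(3-methylbut-2-en-1-yl)phenyl]-5,7-bis(methoxymethoxy)-6,8-bis(3-methylbut-2-en-1-yl)-4H-chromen-4-one F5.
   - Acid methanolysis (3 M HCl, MeOH, 45 °C) then gives 10.

2. Step 6 (C1 insertion, global deprotection and ring closure). During the acid exposure needed to cleave four MOM groups, the freed phenols may add to the neighbouring prenyl double bonds (chroman formation), or the aminomethylene carbon may be lost by hydrolysis before ring closure. The fallback separates deprotection from ring closure and closes the ring under basic conditions; it sets out from 8 and comes back at 10.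
   - The MOM groups of 8 are removed by thiol-assisted Lewis-acid cleavage (ZnBr2, n-PrSH, CH2Cl2, 0 °C, short contact) to give 2-[4-hydroxy-2-methoxy-3-(3-methylbut-2-en-1-yl)phenyl]-1-[2,4,6-trihydroxy-3,5-bis(3-methylbut-2-en-1-yl)phenyl]ethanone F6.
   - F6 is then formylated and cyclised with triethyl orthoformate and morpholine in DMF at 100 °C to give 10.

3. Step 1 (double C-prenylation). Alkylation of the ambident phenolate may stop at the mono stage or run on to geminal (dearomatised) and O-alkylated products, making isolation of 2 inefficient. The fallback installs the two side chains by sigmatropic rearrangement and olefin metathesis; it sets out from 1 and comes back at 2.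
   - Compound 1 is O-allylated (allyl bromide, K2CO3, acetone, reflux) to give 1-[2,4-bis(allyloxy)-6-hydroxyphenyl]ethanone F7.
   - A double aromatic Claisen rearrangement (N,N-diethylaniline, 190 °C) should fill the two free ring positions and give 1-[3,5-diallyl-2,4,6-trihydroxyphenyl]ethanone F8.
   - Cross-metathesis with 2-methylbut-2-ene (Grubbs second-generation catalyst, CH2Cl2, 40 °C) should convert both allyl groups into prenyl groups and give 2.

Further compounds
F1 | step 5 | 1-[2-hydroxy-4,6-bis(methoxymethoxy)-3,5-bis(3-methylbut-2-en-1-yl)phenyl]ethanone | CC(=O)c1c(O)c(CC=C(C)C)c(OCOC)c(CC=C(C)C)c1OCOC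
F2 | step 5 | (E)-3-(dimethylamino)-1-[2-hydroxy-4,6-bis(methoxymethoxy)-3,5-bis(3-methylbut-2-en-1-yl)phenyl]prop-2-en-1-one | CN(C)/C=C/C(=O)c1c(O)c(CC=C(C)C)c(OCOC)c(CC=C(C)C)c1OCOC
F3 | step 5 | 3-iodo-5,7-bis(methoxymethoxy)-6,8-bis(3-methylbut-2-en-1-yl)-4H-chromen-4-one | COCOc1c(CC=C(C)C)c(OCOC)c2c(=O)c(I)coc2c1CC=C(C)C
F4 | step 5 | 2-[2-methoxy-4-(methoxymethoxy)-3-(3-methylbut-2-en-1-yl)phenyl]-4,4,5,5-tetramethyl-1,3,2-dioxaborolane | COCOc1ccc(B2OC(C)(C)C(C)(C)O2)c(OC)c1CC=C(C)C
F5 | step 5 | 3-[2-methoxy-4-(methoxymethoxy)-3-(3-methylbut-2-en-1-yl)phenyl]-5,7-bis(methoxymethoxy)-6,8-bis(3-methylbut-2-en-1-yl)-4H-chromen-4-one | COCOc1ccc(-c2coc3c(CC=C(C)C)c(OCOC)c(CC=C(C)C)c(OCOC)c3c2=O)c(OC)c1CC=C(C)C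
F6 | step 6 | 2-[4-hydroxy-2-methoxy-3-(3-methylbut-2-en-1-yl)phenyl]-1-[2,4,6-trihydroxy-3,5-bis(3-methylbut-2-en-1-yl)phenyl]ethanone | COc1c(CC(=O)c2c(O)c(CC=C(C)C)c(O)c(CC=C(C)C)c2O)ccc(O)c1CC=C(C)C
F7 | step 1 | 1-[2,4-bis(allyloxy)-6-hydroxyphenyl]ethanone | CC(=O)c1c(O)cc(OCC=C)cc1OCC=C
F8 | step 1 | 1-[3,5-diallyl-2,4,6-trihydroxyphenyl]ethanone | CC(=O)c1c(O)c(CC=C)c(O)c(CC=C)c1O
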